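**Retrosynthetic overview**

1. The strategy rests on the only ring of the target, the 2-hydroxy-5-methoxy-1,4-benzoquinone. C1(=O), C2(OH), C3(side chain) and C4(=O) are the four ring carbons of a squaric ester, and C5(OMe)–C6(H) is a two-carbon 2-methoxyvinyl unit.
2. Late disconnections: C2–OH from its isopropyl ether (BCl3), the C2' acetate from a silyl ether, and the quinone from its hydroquinone.
3. Key disconnection C4–C5: thermal ring expansion of a 4-hydroxy-4-(2-methoxyvinyl)cyclobutenone. The six-membered ring is the only ring formed in the route, and it is formed here from the purchased four-membered ring.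
4. C1–C6 comes from addition of (Z)-2-methoxyvinyllithium to a 3-alkyl-4-isopropoxycyclobutenedione; C3–C1' comes from addition of a β-oxido alkyllithium to diisopropyl squarate.
5. The C2' stereocentre comes from (R)-epichlorohydrin, opened at its epoxide CH2 by decylmagnesium bromide.

Key step: step 7

Remark: the ring carbinol carbon created in each of the two organolithium additions forms without control and both epimers are carried on, because this carbon later becomes a carbonyl or an aromatic carbon.

**Route**

Step 1
Reactants: 1 1-bromodecane; 2 (R)-epichlorohydrin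
Product: 4 (R)-1-chlorotridecan-2-ol, via decylmagnesium bromide 3 (not isolated)
Conditions: Mg, THF, rt; then 2, CuI (10 mol %), THF, −40 → −20 °C; sat. aq NH4Cl
Reagents that add atoms: none
Why: Copper-catalysed Grignard opening of a terminal epoxide (SN2 at the unsubstituted ring carbon, faster at low temperature than displacement of the primary chloride), in which the stereocentre of 2 is not a reacting atom and is carried over unchanged as (R).

Step 2
Reactants: 4 (R)-1-chlorotridecan-2-ol; 5 diisopropyl squarate
Product: 8 4-hydroxy-4-[(2R)-2-hydroxytridecyl]-2,3-diisopropoxycyclobut-2-en-1-one, via lithium alkoxide 6 (not isolated), via dilithio species 7 (not isolated)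
Conditions: n-BuLi (1.0 equiv), THF, −78 °C; lithium naphthalenide (LiC10H8, 2.0 equiv, added to a faint persistent green), −78 °C; cannulate into 5, THF, −78 °C; sat. aq NH4Cl at −78 °C
Reagents that add atoms: none
Why: O-Deprotonation followed by reductive lithiation of the C–Cl bond by the naphthalene radical anion gives a β-oxido alkyllithium that holds at −78 °C because lithium oxide is a poor leaving group, and its 1,2-addition to one carbonyl of the squaric ester is the standard organolithium addition to squarates; the C2' centre is not involved and stays (R), while the new ring carbinol centre forms unselectively and is removed in step 4.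

Step 3
Reactants: 8 4-hydroxy-4-[(2R)-2-hydroxytridecyl]-2,3-diisopropoxycyclobut-2-en-1-one
Product: 9 4-[(2R)-2-(tert-butyldimethylsilyloxy)tridecyl]-4-hydroxy-2,3-diisopropoxycyclobut-2-en-1-one
Conditions: TBSCl, imidazole, DMF, rt
Reagents that add atoms: tert-butyldimethylsilyl chloride (TBSCl), CC(C)(C)[Si](C)(C)Cl
Why: Standard silyl ether formation, selective for the secondary alcohol because the tertiary ring carbinol is too hindered to be silylated by TBSCl and imidazole; no stereocentre is touched, and the masked hydroxyl can no longer attack the neighbouring vinylogous ester carbon.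

Step 4
Reactants: 9 4-[(2R)-2-(tert-butyldimethylsilyloxy)tridecyl]-4-hydroxy-2,3-diisopropoxycyclobut-2-en-1-one
Product: 10 3-[(2R)-2-(tert-butyldimethylsilyloxy)tridecyl]-4-isopropoxycyclobut-3-ene-1,2-dione
Conditions: 12 M HCl (cat.), CH2Cl2, 0 °C → rt, short contact; aq NaHCO3
Reagents that add atoms: water, O
Why: Acid-catalysed rearrangement of a squarate 1,2-adduct, in which the tertiary carbinol ionises to an alkoxy-stabilised cyclobutenyl cation, water adds at the isopropoxy-bearing terminus and the hemiketal loses propan-2-ol to give the cyclobutenedione; the brief two-phase contact with catalytic acid should spare the secondary silyl ether, and the ring carbinol stereocentre disappears.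

Step 5
Reactants: 11 methyl vinyl ether
Product: 13 (Z)-1-bromo-2-methoxyethene, via 1,2-dibromo-1-methoxyethane 12 (not isolated)
Conditions: Br2, pentane, −78 °C; then PhNEt2, 90 °C, fractional distillation
Reagents that add atoms: bromine, BrBr
Why: Electrophilic addition of bromine to the enol ether followed by amine-promoted dehydrobromination of the α-bromo ether, an elimination known for the ethyl homologue to give mainly the (Z)-2-bromovinyl ether; any minor (E)-isomer would lead to the same hydroquinone in step 7.

Step 6
Reactants: 10 3-[(2R)-2-(tert-butyldimethylsilyloxy)tridecyl]-4-isopropoxycyclobut-3-ene-1,2-dione; 13 (Z)-1-bromo-2-methoxyethene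
Product: 15 4-hydroxy-3-isopropoxy-4-[(Z)-2-methoxyethenyl]-2-[(2R)-2-(tert-butyldimethylsilyloxy)tridecyl]cyclobut-2-en-1-one, via (Z)-2-methoxyvinyllithium 14 (not isolated)
Conditions: 13, t-BuLi (2.0 equiv), Et2O, −78 °C; cannulate into 10, THF, −78 °C; sat. aq NH4Cl at −78 °C; Et3N-deactivated silica
Reagents that add atoms: none
Why: Bromine–lithium exchange proceeds with retention of alkene geometry to the oxygen-chelated (Z)-2-methoxyvinyllithium, which adds 1,2 to the more electrophilic, ketone-like carbonyl of 10 (the one bonded to the isopropoxy-bearing carbon; the other is deactivated as a vinylogous ester), as is usual for 3-alkoxy-4-alkylcyclobutenediones; the new carbinol centre forms as a mixture and is lost in step 7.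

Step 7
Reactants: 15 4-hydroxy-3-isopropoxy-4-[(Z)-2-methoxyethenyl]-2-[(2R)-2-(tert-butyldimethylsilyloxy)tridecyl]cyclobut-2-en-1-one
Product: 18 3-isopropoxy-6-methoxy-2-[(2R)-2-(tert-butyldimethylsilyloxy)tridecyl]benzene-1,4-diol, via dienylketene 16 (not isolated), via cyclohexadienone 17 (not isolated)
Conditions: toluene (degassed, dilute), 110 °C, Ar, base-washed glassware; crude product used at once
Reagents that add atoms: none
Why: Heating opens the strained cyclobutenone by conrotatory 4π electrocyclic cleavage of the bond between the carbonyl carbon and the carbinol carbon, giving dienylketene 16; its ketene carbon then bonds to the methoxy-bearing vinyl carbon in a thermal 6π electrocyclisation (new bond C4–C5 of the target) to give dienone 17, which enolises to the aromatic hydroquinone 18. The closest known reaction type is the Moore rearrangement of squarate-derived 4-alkenyl-4-hydroxycyclobutenones. The one ring formed, the six-membered carbocycle, closes by 6π electrocyclisation of a triene whose ketene terminus has no substituent to rotate, and strain release in the first event and aromatisation in the last drive it forward. No stereocentre is set: the sp3 carbon of 17 is lost on enolisation, the carbinol centre of 15 becomes a phenol carbon, and the silyl-protected C2' centre is not a reacting atom. The selectivity needed is torquoselectivity in the ring opening, and it is secured by the hydroxyl on the breaking bond, a donor that rotates outward and so turns the methoxyvinyl group inward toward the ketene; rotation the other way would let the hydroxyl add to the ketene and form a furanone. The placement of isopropoxy, side chain, methoxy and hydrogen around the ring is already fixed by the connectivity of 15, and base-washed glassware keeps the acid-labile γ-hydroxy enol ether intact until it has opened.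

Step 8
Reactants: 18 3-isopropoxy-6-methoxy-2-[(2R)-2-(tert-butyldimethylsilyloxy)tridecyl]benzene-1,4-diol
Product: 19 2-isopropoxy-5-methoxy-3-[(2R)-2-(tert-butyldimethylsilyloxy)tridecyl]cyclohexa-2,5-diene-1,4-dione
Conditions: Ag2O, MgSO4, Et2O, rt
Reagents that add atoms: none
Why: Two-electron oxidation of a hydroquinone to the 1,4-benzoquinone with Ag2O under neutral conditions, which should leave the silyl ether and both alkoxy groups untouched.

Step 9
Reactants: 19 2-isopropoxy-5-methoxy-3-[(2R)-2-(tert-butyldimethylsilyloxy)tridecyl]cyclohexa-2,5-diene-1,4-dione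
Product: 20 3-[(2R)-2-hydroxytridecyl]-2-isopropoxy-5-methoxycyclohexa-2,5-diene-1,4-dione
Conditions: HF·pyridine, pyridine, THF, 0 °C → rt
Reagents that add atoms: none
Why: Fluoride-driven cleavage of the Si–O bond (formation of the strong Si–F bond) under buffered, non-basic conditions that a quinone tolerates; the C–O bond at C2' is not broken, so the (R) configuration is kept.

Step 10
Reactants: 20 3-[(2R)-2-hydroxytridecyl]-2-isopropoxy-5-methoxycyclohexa-2,5-diene-1,4-dione
Product: 21 (2R)-1-(2-isopropoxy-5-methoxy-3,6-dioxocyclohexa-1,4-dien-1-yl)tridecan-2-yl acetate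
Conditions: Ac2O, pyridine, 4-(dimethylamino)pyridine (cat.), CH2Cl2, 0 °C
Reagents that add atoms: acetic anhydride, CC(=O)OC(C)=O
Why: Nucleophile-catalysed O-acylation of the secondary alcohol, with retention at C2' because only the O–H bond reacts, while the ring oxygen at C2 is still masked as its isopropyl ether and so cannot be acetylated.

Step 11
Reactants: 21 (2R)-1-(2-isopropoxy-5-methoxy-3,6-dioxocyclohexa-1,4-dien-1-yl)tridecan-2-yl acetate
Product: 22 (2R)-1-(2-hydroxy-5-methoxy-3,6-dioxocyclohexa-1,4-dien-1-yl)tridecan-2-yl acetate
Conditions: BCl3 (1 M in CH2Cl2), CH2Cl2, −78 °C; then H2O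
Reagents that add atoms: none
Why: Lewis-acid dealkylation in which BCl3 binds between the C1 carbonyl and the isopropoxy oxygen and the secondary alkyl–oxygen bond ionises far faster than the methyl–oxygen bond at C5 can be cut, the known preference of BCl3 for isopropyl over methyl ethers; at −78 °C the acetate and the C2' centre should survive.

**Compound list**

1 | 1-bromodecane | CCCCCCCCCCBr | starting material
2 | (R)-epichlorohydrin | ClC[C@H]1CO1 | starting material
3 | decylmagnesium bromide | CCCCCCCCCC[Mg]Br | intermediate (not isolated)
4 | (R)-1-chlorotridecan-2-ol | CCCCCCCCCCC[C@H](CCl)O | intermediate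
5 | diisopropyl squarate (3,4-diisopropoxycyclobut-3-ene-1,2-dione) | CC(C)OC1=C(OC(C)C)C(=O)C1=O | starting material
6 | lithium (2R)-1-chlorotridecan-2-olate | CCCCCCCCCCC[C@H](CCl)O[Li] | intermediate (not isolated)
7 | lithium (2S)-1-lithiotridecan-2-olate (same spatial arrangement as 4; the descriptor changes because CH2Li ranks below the alkyl chain) | CCCCCCCCCCC[C@H](C[Li])O[Li] | intermediate (not isolated)
8 | 4-hydroxy-4-[(2R)-2-hydroxytridecyl]-2,3-diisopropoxycyclobut-2-en-1-one (both epimers at C4) | CCCCCCCCCCC[C@H](CC1(O)C(OC(C)C)=C(OC(C)C)C1=O)O | intermediate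
9 | 4-[(2R)-2-(tert-butyldimethylsilyloxy)tridecyl]-4-hydroxy-2,3-diisopropoxycyclobut-2-en-1-one (both epimers at C4) | CCCCCCCCCCC[C@H](CC1(O)C(OC(C)C)=C(OC(C)C)C1=O)O[Si](C)(C)C(C)(C)C | intermediate
10 | 3-[(2R)-2-(tert-butyldimethylsilyloxy)tridecyl]-4-isopropoxycyclobut-3-ene-1,2-dione | CCCCCCCCCCC[C@H](CC1=C(OC(C)C)C(=O)C1=O)O[Si](C)(C)C(C)(C)C | intermediate
11 | methyl vinyl ether | COC=C | starting material
12 | 1,2-dibromo-1-methoxyethane (racemic) | COC(Br)CBr | intermediate (not isolated)
13 | (Z)-1-bromo-2-methoxyethene | CO/C=C\Br | intermediate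
14 | (Z)-2-methoxyvinyllithium | CO/C=C\[Li] | intermediate (not isolated)
15 | 4-hydroxy-3-isopropoxy-4-[(Z)-2-methoxyethenyl]-2-[(2R)-2-(tert-butyldimethylsilyloxy)tridecyl]cyclobut-2-en-1-one (both epimers at C4) | CCCCCCCCCCC[C@H](CC1=C(OC(C)C)C(O)(/C=C\OC)C1=O)O[Si](C)(C)C(C)(C)C | intermediate
16 | (3Z,5Z)-4-hydroxy-3-isopropoxy-6-methoxy-2-[(2R)-2-(tert-butyldimethylsilyloxy)tridecyl]hexa-1,3,5-trien-1-one | CCCCCCCCCCC[C@H](CC(=C=O)/C(OC(C)C)=C(O)\C=C/OC)O[Si](C)(C)C(C)(C)C | intermediate (not isolated)
17 | 4-hydroxy-3-isopropoxy-6-methoxy-2-[(2R)-2-(tert-butyldimethylsilyloxy)tridecyl]cyclohexa-2,4-dien-1-one (either configuration at C6) | CCCCCCCCCCC[C@H](CC1=C(OC(C)C)C(O)=CC(OC)C1=O)O[Si](C)(C)C(C)(C)C | intermediate (not isolated)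
18 | 3-isopropoxy-6-methoxy-2-[(2R)-2-(tert-butyldimethylsilyloxy)tridecyl]benzene-1,4-diol | CCCCCCCCCCC[C@H](Cc1c(O)c(OC)cc(O)c1OC(C)C)O[Si](C)(C)C(C)(C)C | intermediate
19 | 2-isopropoxy-5-methoxy-3-[(2R)-2-(tert-butyldimethylsilyloxy)tridecyl]cyclohexa-2,5-diene-1,4-dione | CCCCCCCCCCC[C@H](CC1=C(OC(C)C)C(=O)C=C(OC)C1=O)O[Si](C)(C)C(C)(C)C | intermediate
20 | 3-[(2R)-2-hydroxytridecyl]-2-isopropoxy-5-methoxycyclohexa-2,5-diene-1,4-dione | CCCCCCCCCCC[C@H](CC1=C(OC(C)C)C(=O)C=C(OC)C1=O)O | intermediate
21 | (2R)-1-(2-isopropoxy-5-methoxy-3,6-dioxocyclohexa-1,4-dien-1-yl)tridecan-2-yl acetate | CCCCCCCCCCC[C@H](CC1=C(OC(C)C)C(=O)C=C(OC)C1=O)OC(C)=O | intermediate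
22 | (2R)-1-(2-hydroxy-5-methoxy-3,6-dioxocyclohexa-1,4-dien-1-yl)tridecan-2-yl acetate | CCCCCCCCCCC[C@H](CC1=C(O)C(=O)C=C(OC)C1=O)OC(C)=O | target

**Totals**

Total step count: 11. Longest linear sequence: 10 steps (steps 1–4 and 6–11, from 1-bromodecane and (R)-epichlorohydrin); step 5 is a one-step side branch.

**Steps most likely to fail**

Step 2. The carbanion may be lost before the C–C bond forms: lithium oxide can be eliminated on local warming, radical anion left in the solution can transfer an electron to the squaric ester, and if the adduct warms before the quench the side-chain alkoxide can close onto the neighbouring isopropoxy-bearing ring carbon. The fallback sets out from 4 and comes back at 8. Halide exchange (NaI, butanone, reflux; Finkelstein reaction) should give (R)-1-iodotridecan-2-ol F1. t-BuLi (3 equiv, Et2O–pentane, −100 °C) then removes the hydroxyl proton and exchanges iodine for lithium in a two-electron process, so that 7 forms with no electron-transfer reagent in the flask. Anhydrous CeCl3 (THF slurry, −78 °C) converts 7 into the less basic and less reducing organocerium reagent, lithium (2R)-1-(dichlorocerio)tridecan-2-olate F2, which is added to 5 at −78 °C and quenched cold to give 8.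

Step 11. The two vinylogous ester groups may not be told apart well enough: the methyl group may be lost as well, chloride may replace an alkoxy group on the activated ring, or the Lewis acid may cleave the acetate. The fallback sets out from 21 and comes back at 22, and moves the dealkylation to the aromatic oxidation level, where the preference of BCl3 for aryl isopropyl over aryl methyl ethers is well established. Na2S2O4 (aq, EtOAc) should reduce 21 to the hydroquinone (2R)-1-(2,5-dihydroxy-6-isopropoxy-3-methoxyphenyl)tridecan-2-yl acetate F5. BCl3 (CH2Cl2, −78 → 0 °C) should then cleave only the isopropyl ether to give (2R)-1-(2,3,6-trihydroxy-5-methoxyphenyl)tridecan-2-yl acetate F6. This hydroxyhydroquinone should oxidise on exposure to air, or with Ag2O, to the 2-hydroxy-1,4-benzoquinone 22.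

Step 7. The γ-hydroxy enol ether of 15 may ionise and lose methanol under trace acid or on heating before the four-membered ring opens, and a share of the material may open with the hydroxyl turned inward and be diverted to a furanone. The fallback sets out from 10 and comes back at 19, replacing steps 6 to 8 with the alkynyl variant of the same ring expansion. Lithium methoxyacetylide F3 (from chloroacetaldehyde dimethyl acetal and LiNEt2, 3 equiv, THF, 0 °C) is added at −78 °C to the ketone-like carbonyl of 10 to give 4-hydroxy-3-isopropoxy-4-(methoxyethynyl)-2-[(2R)-2-(tert-butyldimethylsilyloxy)tridecyl]cyclobut-2-en-1-one F4. Heating F4 (p-xylene, 138 °C) should open it to an enynylketene that closes to a six-membered diradical; transfer of the hydroxyl hydrogen to the ring radical carbon gives quinone 19 directly, with no enol ether in the precursor and no separate oxidation.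

**Further compounds**

F1 | step 2 | (R)-1-iodotridecan-2-ol | CCCCCCCCCCC[C@H](CI)O
F2 | step 2 | lithium (2R)-1-(dichlorocerio)tridecan-2-olate (same spatial arrangement as 7) | CCCCCCCCCCC[C@H](C[Ce](Cl)Cl)O[Li]
F3 | step 7 | lithium methoxyacetylide | COC#C[Li]
F4 | step 7 | 4-hydroxy-3-isopropoxy-4-(methoxyethynyl)-2-[(2R)-2-(tert-butyldimethylsilyloxy)tridecyl]cyclobut-2-en-1-one | CCCCCCCCCCC[C@H](CC1=C(OC(C)C)C(O)(C#COC)C1=O)O[Si](C)(C)C(C)(C)C
F5 | step 11 | (2R)-1-(2,5-dihydroxy-6-isopropoxy-3-methoxyphenyl)tridecan-2-yl acetate | CCCCCCCCCCC[C@H](Cc1c(O)c(OC)cc(O)c1OC(C)C)OC(C)=O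
F6 | step 11 | (2R)-1-(2,3,6-trihydroxy-5-methoxyphenyl)tridecan-2-yl acetate | CCCCCCCCCCC[C@H](Cc1c(O)c(OC)cc(O)c1O)OC(C)=O
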